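Ring C (cyclohexene C1–C6; C1 quaternary with methyl and the styryl arm to coumarin A, C6 carrying coumarin B, C4=C5 alkene) is disconnected at C1–CH3 and C6–aryl. Methyl and aryl are trans on the adjacent atoms C1 and C6, so both bonds are made in one operation by anti addition across the C1=C6 alkene of a cyclic dienyl boronate. Methyllithium gives the borate, and a chiral arylpalladium triflate induces methyl migration from boron to C1 and delivers aryl to C6, setting both stereocentres. Boron stays at C1 and is later exchanged for vinyl. The precursor is 4-methylcyclohexa-1,3-dienyl pinacol boronate; the aryl partner is symmetrical 2,6-dimethoxyphenyl triflate, a masked coumarin B.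

Key step: step 5

Remarks
- Atom labels: ring C is C1 (quaternary) – C2H2 – C3H2 – C4(CH3)=C5H – C6H(aryl). Coumarin A sits on the ethenyl bridge, coumarin B on C6.
- The facial preference of the ferrocene bisphosphine for a cyclic dienyl borate cannot be predicted, so the ligand enantiomer that leads to the drawn configuration is identified by a test reaction.
- The phenol oxygen of coumarin B is carried as a methyl ether. The triflate is then one step from a commercial phenol and is symmetrical. Unmasking is done with thiolate under basic conditions before any coumarin is present, because a free phenol next to the C4=C5 alkene would add across it under acid.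
- After step 6 the C1 alkenyl group and the C4=C5 alkene form a 1,5-diene through the C1–C6 bond. All later steps therefore stay at or below about 120 °C to exclude Cope rearrangement, and coumarin B is closed by an intramolecular Wittig reaction, not a high-temperature condensation.
- Dienyl boronate 7 is air-sensitive (aromatisation, dimerisation) and is used soon after it is made.

Step 1
Reactants: 1 4-methylanisole
Product: 3 4-methylcyclohex-3-en-1-one, via 1-methoxy-4-methylcyclohexa-1,4-diene 2 (not isolated)
Conditions: Li, NH3(l), t-BuOH, THF, −78 → −33 °C; crude enol ether, (CO2H)2 (cat.), MeOH/H2O, rt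
Reagents that add atoms: water, O
Why: Birch reduction leaves the two ring alkenes at the methoxy- and methyl-bearing carbons, and oxalic acid hydrolyses the enol ether under conditions too mild to move the remaining alkene into conjugation.

Step 2
Reactants: 3 4-methylcyclohex-3-en-1-one
Product: 5 4-methylcyclohexa-1,3-dien-1-yl trifluoromethanesulfonate, via lithium dienolate 4 (not isolated)
Conditions: LiN(SiMe3)2, THF, −78 °C (ketone added to the base); PhNTf2, −78 → 0 °C
Reagents that add atoms: N-phenylbis(trifluoromethanesulfonimide), O=S(=O)(N(c1ccccc1)S(=O)(=O)C(F)(F)F)C(F)(F)F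
Why: The hydrogens on the carbon between the carbonyl group and the ring alkene are the most acidic, so the amide base should give the through-conjugated lithium dienolate, which is sulfonylated on oxygen (enol triflate formation).

Step 3
Reactants: 5 4-methylcyclohexa-1,3-dien-1-yl trifluoromethanesulfonate, 6 bis(pinacolato)diboron
Product: 7 4,4,5,5-tetramethyl-2-(4-methylcyclohexa-1,3-dien-1-yl)-1,3,2-dioxaborolane
Conditions: PdCl2(PPh3)2 (3 mol %), PPh3, KOPh, toluene, 50 °C, argon
Reagents that add atoms: none
Why: Miyaura borylation of an alkenyl triflate (oxidative addition to zerovalent palladium, phenoxide-assisted transmetallation from the diboron reagent, reductive elimination) should keep the diene in place under these mild conditions.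

Step 4
Reactants: 8 2,6-dimethoxyphenol
Product: 9 2,6-dimethoxyphenyl trifluoromethanesulfonate
Conditions: Tf2O, pyridine, CH2Cl2, 0 °C
Reagents that add atoms: trifluoromethanesulfonic anhydride, O=S(=O)(OS(=O)(=O)C(F)(F)F)C(F)(F)F
Why: O-sulfonylation of a phenol gives a symmetrical aryl triflate that already carries both oxygen atoms needed for coumarin B.

Step 5
Reactants: 7 4,4,5,5-tetramethyl-2-(4-methylcyclohexa-1,3-dien-1-yl)-1,3,2-dioxaborolane, 9 2,6-dimethoxyphenyl trifluoromethanesulfonate, 10 methyllithium
Product: 12 2-[(1R,2R)-2-(2,6-dimethoxyphenyl)-1,4-dimethylcyclohex-3-en-1-yl]-4,4,5,5-tetramethyl-1,3,2-dioxaborolane (boron on C1 cis to the aryl group on C6; methyl trans to aryl), via lithium dienyl(methyl)borate 11 (not isolated)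
Conditions: MeLi (halide-free, Et2O), THF, 0 °C → rt; then 9, Pd(OAc)2 (3 mol %), the Mandyphos ligand 1,1′-bis[bis(4-methoxy-3,5-dimethylphenyl)phosphino]-2,2′-bis[(dimethylamino)(phenyl)methyl]ferrocene (3.6 mol %, the enantiomer that gives (1R,2R)-12), THF, 60 °C
Reagents that add atoms: none
Why: Proposed new method: zerovalent palladium formed from Pd(OAc)2 and the bisphosphine inserts into the C–O bond of triflate 9, and the cationic arylpalladium, which the triflate counter-ion leaves with a free site, binds the C1=C6 alkene of borate 11 as a π-acid, so that methyl shifts from boron to C1 on the face opposite to palladium and an arylpalladium allyl species spanning C4–C5–C6 results. Reductive elimination at C6 then places the aryl group on the face that palladium held, so C1–CH3 and C6–aryl form anti (methyl trans to aryl, boron cis to aryl) and no ring is closed. The closest known reaction type is the enantioselective palladium-catalysed conjunctive coupling of alkenylboron ate complexes with aryl triflates through a 1,2-metallate shift, whose precedent covers open-chain vinyl and substituted alkenyl boronates, including α-substituted ones that give tertiary boronates, whereas a ring-embedded conjugated dienyl boronate has not been used. The configuration at C6 is set by the diene face that the chiral ligand allows palladium to take, and that at C1 follows from it through the anti-periplanar shift and the stereoretentive reductive elimination. The step needs arylation at C6 and not at C4, which the C4 methyl group should secure because a quaternary centre would have to form there. It also needs methyl migration to outrun direct transfer of the dienyl group to palladium, which halide-free methyllithium, the triflate leaving group and the hindered pinacol ligand on boron should favour.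

Step 6
Reactants: 12 2-[(1R,2R)-2-(2,6-dimethoxyphenyl)-1,4-dimethylcyclohex-3-en-1-yl]-4,4,5,5-tetramethyl-1,3,2-dioxaborolane
Product: 15 2-[(1R,6R)-6-ethenyl-3,6-dimethylcyclohex-2-en-1-yl]-1,3-dimethoxybenzene, via lithium vinyl borate 13 (not isolated), via β-iodoalkyl boronate 14 (not isolated)
Conditions: CH2=CHLi (from Sn(CH=CH2)4, n-BuLi), THF, −78 °C → rt; I2, MeOH, −78 °C; NaOMe, MeOH, −78 °C → rt
Reagents that add atoms: vinyllithium, [Li]C=C (made in the flask from tetravinylstannane, C=C[Sn](C=C)(C=C)C=C)
Why: Zweifel olefination: vinyllithium adds to boron, iodine activates the vinyl group, the tertiary ring carbon migrates from boron to carbon with retention of configuration, and methoxide causes anti elimination of boron and iodide, so the C1 stereocentre is carried over unchanged.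

Step 7
Reactants: 15 2-[(1R,6R)-6-ethenyl-3,6-dimethylcyclohex-2-en-1-yl]-1,3-dimethoxybenzene
Product: 16 2-[(1R,6R)-6-ethenyl-3,6-dimethylcyclohex-2-en-1-yl]-3-methoxyphenol
Conditions: NaSEt, DMF, 110–120 °C
Reagents that add atoms: none
Why: Nucleophilic demethylation of an aryl methyl ether by thiolate (SN2 at the methyl carbon) should stop after one of the two equivalent methoxy groups because the phenoxide formed resists a second attack, and the basic medium leaves the alkenes untouched.

Step 8
Reactants: 16 2-[(1R,6R)-6-ethenyl-3,6-dimethylcyclohex-2-en-1-yl]-3-methoxyphenol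
Product: 17 3-[(1R,6R)-6-ethenyl-3,6-dimethylcyclohex-2-en-1-yl]-2-hydroxy-4-methoxybenzaldehyde
Conditions: MgCl2, Et3N, (CH2O)n, MeCN, 80 °C
Reagents that add atoms: paraformaldehyde (as formaldehyde), C=O
Why: Magnesium-mediated ortho-formylation of a phenol (Casnati–Skattebøl reaction) directs formaldehyde to the only free ortho position, which is also para to the methoxy group, and a second formaldehyde oxidises the benzylic alkoxide to the aldehyde.

Step 9
Reactants: 17 3-[(1R,6R)-6-ethenyl-3,6-dimethylcyclohex-2-en-1-yl]-2-hydroxy-4-methoxybenzaldehyde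
Product: 19 8-[(1R,6R)-6-ethenyl-3,6-dimethylcyclohex-2-en-1-yl]-7-methoxy-2H-chromen-2-one, via ester ylide 18 (not isolated)
Conditions: Ph3P=C=C=O, toluene, 100 °C
Reagents that add atoms: (triphenylphosphoranylidene)ketene, O=C=C=P(c1ccccc1)(c1ccccc1)c1ccccc1
Why: The phenol adds to the ketene ylide to give the ester-stabilised ylide 18, which closes by intramolecular Wittig reaction with the ortho aldehyde, the six-membered ring enforcing the cis alkene of the coumarin at moderate temperature.

Step 10
Reactants: 20 umbelliferone (7-hydroxy-2H-chromen-2-one)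
Product: 21 7-hydroxy-8-iodo-2H-chromen-2-one
Conditions: I2, KI, aq. NH3, rt
Reagents that add atoms: iodine, I-I
Why: Electrophilic aromatic iodination of the phenoxide in aqueous ammonia takes place at C8, the ortho position lying between the two ring oxygens.

Step 11
Reactants: 21 7-hydroxy-8-iodo-2H-chromen-2-one
Product: 22 8-iodo-7-methoxy-2H-chromen-2-one
Conditions: MeI, K2CO3, acetone, reflux
Reagents that add atoms: iodomethane, CI
Why: Williamson O-methylation of the phenol.

Step 12
Reactants: 19 8-[(1R,6R)-6-ethenyl-3,6-dimethylcyclohex-2-en-1-yl]-7-methoxy-2H-chromen-2-one, 22 8-iodo-7-methoxy-2H-chromen-2-one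
Product: 23 7-methoxy-8-[(E)-2-[(1R,2R)-2-(7-methoxy-2-oxo-2H-chromen-8-yl)-1,4-dimethylcyclohex-3-en-1-yl]ethenyl]-2H-chromen-2-one
Conditions: Pd(OAc)2 (10 mol %), P(o-tol)3 (20 mol %), Et3N, DMF, 90 °C
Reagents that add atoms: none
Why: Mizoroki–Heck reaction: the arylpalladium iodide adds its aryl group to the terminal carbon of the only monosubstituted alkene, and because C1 is quaternary β-hydride elimination can only give the conjugated E-alkene, with both stereocentres untouched.

Compound list
1 | 4-methylanisole | COc1ccc(C)cc1 | starting material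
2 | 1-methoxy-4-methylcyclohexa-1,4-diene | COC1=CCC(C)=CC1 | intermediate
3 | 4-methylcyclohex-3-en-1-one | O=C1CC=C(C)CC1 | intermediate
4 | lithium 4-methylcyclohexa-1,3-dien-1-olate | [Li+].CC1=CC=C([O-])CC1 | intermediate
5 | 4-methylcyclohexa-1,3-dien-1-yl trifluoromethanesulfonate | CC1=CC=C(OS(=O)(=O)C(F)(F)F)CC1 | intermediate
6 | bis(pinacolato)diboron | CC1(C)OB(OC1(C)C)B1OC(C)(C)C(C)(C)O1 | starting material
7 | 4,4,5,5-tetramethyl-2-(4-methylcyclohexa-1,3-dien-1-yl)-1,3,2-dioxaborolane | CC1=CC=C(B2OC(C)(C)C(C)(C)O2)CC1 | intermediate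
8 | 2,6-dimethoxyphenol | COc1cccc(OC)c1O | starting material
9 | 2,6-dimethoxyphenyl trifluoromethanesulfonate | COc1cccc(OC)c1OS(=O)(=O)C(F)(F)F | intermediate
10 | methyllithium | [Li]C | starting material
11 | lithium methyl(4-methylcyclohexa-1,3-dien-1-yl)(pinacolato)borate | [Li+].CC1=CC=C(CC1)[B-]1(C)OC(C)(C)C(C)(C)O1 | intermediate
12 | 2-[(1R,2R)-2-(2,6-dimethoxyphenyl)-1,4-dimethylcyclohex-3-en-1-yl]-4,4,5,5-tetramethyl-1,3,2-dioxaborolane (boron cis to aryl, methyl trans to aryl) | CC1(C)OB(OC1(C)C)[C@@]2(C)CCC(C)=C[C@H]2c2c(OC)cccc2OC | intermediate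
13 | lithium ethenyl[(1R,2R)-2-(2,6-dimethoxyphenyl)-1,4-dimethylcyclohex-3-en-1-yl](pinacolato)borate | [Li+].C=C[B-]1(OC(C)(C)C(C)(C)O1)[C@@]2(C)CCC(C)=C[C@H]2c2c(OC)cccc2OC | intermediate
14 | 2-{1-[(1R,2R)-2-(2,6-dimethoxyphenyl)-1,4-dimethylcyclohex-3-en-1-yl]-2-iodoethyl}-4,4,5,5-tetramethyl-1,3,2-dioxaborolane (boron-bearing carbon of either configuration) | ICC(B1OC(C)(C)C(C)(C)O1)[C@@]2(C)CCC(C)=C[C@H]2c2c(OC)cccc2OC | intermediate
15 | 2-[(1R,6R)-6-ethenyl-3,6-dimethylcyclohex-2-en-1-yl]-1,3-dimethoxybenzene (vinyl cis to aryl) | C=C[C@@]1(C)CCC(C)=C[C@H]1c1c(OC)cccc1OC | intermediate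
16 | 2-[(1R,6R)-6-ethenyl-3,6-dimethylcyclohex-2-en-1-yl]-3-methoxyphenol | C=C[C@@]1(C)CCC(C)=C[C@H]1c1c(O)cccc1OC | intermediate
17 | 3-[(1R,6R)-6-ethenyl-3,6-dimethylcyclohex-2-en-1-yl]-2-hydroxy-4-methoxybenzaldehyde | C=C[C@@]1(C)CCC(C)=C[C@H]1c1c(O)c(C=O)ccc1OC | intermediate
18 | 2-[(1R,6R)-6-ethenyl-3,6-dimethylcyclohex-2-en-1-yl]-6-formyl-3-methoxyphenyl (triphenylphosphoranylidene)acetate | C=C[C@@]1(C)CCC(C)=C[C@H]1c1c(OC(=O)C=P(c2ccccc2)(c2ccccc2)c2ccccc2)c(C=O)ccc1OC | intermediate
19 | 8-[(1R,6R)-6-ethenyl-3,6-dimethylcyclohex-2-en-1-yl]-7-methoxy-2H-chromen-2-one | C=C[C@@]1(C)CCC(C)=C[C@H]1c1c(OC)ccc2ccc(=O)oc12 | intermediate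
20 | umbelliferone (7-hydroxy-2H-chromen-2-one) | O=c1ccc2ccc(O)cc2o1 | starting material
21 | 7-hydroxy-8-iodo-2H-chromen-2-one | O=c1ccc2ccc(O)c(I)c2o1 | intermediate
22 | 8-iodo-7-methoxy-2H-chromen-2-one | COc1ccc2ccc(=O)oc2c1I | intermediate
23 | 7-methoxy-8-[(E)-2-[(1R,2R)-2-(7-methoxy-2-oxo-2H-chromen-8-yl)-1,4-dimethylcyclohex-3-en-1-yl]ethenyl]-2H-chromen-2-one | COc1ccc2ccc(=O)oc2c1/C=C/[C@@]1(C)CCC(C)=C[C@H]1c1c(OC)ccc2ccc(=O)oc12 | target

Total step count: 12.
Longest linear sequence: 9 steps (1, 2, 3, 5, 6, 7, 8, 9, 12).

Steps most likely to fail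

1. Step 5. Direct transfer of the dienyl group from boron to palladium could compete with methyl migration. The allylpalladium intermediate could also be arylated at C4 or lose a β-hydrogen. The doubly ortho-substituted aryl group could slow oxidative addition and reductive elimination, and facial selection by the ligand could be weak. The fallback uses known chemistry; it sets out from triflate 9 and returns at 15, so that steps 5 and 6 are both replaced.
   - Hydroboration of 2-methylbut-1-en-3-yne with pinacolborane (Cp2Zr(H)Cl cat.) gives 4,4,5,5-tetramethyl-2-[(1E)-3-methylbuta-1,3-dien-1-yl]-1,3,2-dioxaborolane F1.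
   - Suzuki–Miyaura coupling of F1 with 9 (Pd(OAc)2, SPhos, K3PO4, THF/H2O, 60 °C) gives 1,3-dimethoxy-2-[(1E)-3-methylbuta-1,3-dien-1-yl]benzene F2.
   - An enantioselective Diels–Alder reaction of F2 with methacrolein follows, catalysed by a chiral oxazaborolidinium triflimide (from the diphenylprolinol-derived o-tolyl oxazaborolidine and HNTf2, CH2Cl2, −78 → −40 °C). The aryl and methyl groups of the diene and the formyl group of the dienophile reinforce one another in orientation, and the endo mode should place formyl cis to aryl, giving (1S,2S)-2-(2,6-dimethoxyphenyl)-1,4-dimethylcyclohex-3-ene-1-carbaldehyde F3. The catalyst antipode is chosen for this enantiomer.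
   - Wittig methylenation (Ph3PCH3Br, KOt-Bu, THF, 0 °C) converts F3 into 15.

2. Step 6. Borate formation at the hindered tertiary boron could be incomplete, or iodine could be consumed by the electron-rich arene and the ring alkene before the 1,2-shift. The fallback sets out from 12 and returns at 15.
   - Matteson homologation with chloromethyllithium (BrCH2Cl, n-BuLi, THF, −78 °C → rt), a smaller and more reactive nucleophile that needs no iodine, gives 2-{[(1S,2R)-2-(2,6-dimethoxyphenyl)-1,4-dimethylcyclohex-3-en-1-yl]methyl}-4,4,5,5-tetramethyl-1,3,2-dioxaborolane F4, with retention at C1.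
   - Oxidation (H2O2, NaOH, THF, 0 °C) gives [(1S,2R)-2-(2,6-dimethoxyphenyl)-1,4-dimethylcyclohex-3-en-1-yl]methanol F5.
   - Dess–Martin oxidation gives the aldehyde (1S,2S)-2-(2,6-dimethoxyphenyl)-1,4-dimethylcyclohex-3-ene-1-carbaldehyde F3, and Wittig methylenation as above gives 15.

3. Step 12. Insertion of the hindered alkene into the hindered arylpalladium species could be slow, so that reduction of the iodide or arylation of the coumarin alkene takes over. The fallback sets out from 22 and returns at 23.
   - Suzuki–Miyaura vinylation of 22 with potassium vinyltrifluoroborate (PdCl2(dppf), Cs2CO3, THF/H2O, 80 °C) gives 8-ethenyl-7-methoxy-2H-chromen-2-one F6.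
   - Alkene cross-metathesis of 19 with F6 (second-generation Hoveyda–Grubbs catalyst, toluene, 60 °C) releases ethene and should give the E-alkene 23. The trisubstituted ring alkene and the lactone alkenes are expected to stay out of the metathesis.

Further compounds
F1 | step 5 | 4,4,5,5-tetramethyl-2-[(1E)-3-methylbuta-1,3-dien-1-yl]-1,3,2-dioxaborolane | CC(=C)/C=C/B1OC(C)(C)C(C)(C)O1
F2 | step 5 | 1,3-dimethoxy-2-[(1E)-3-methylbuta-1,3-dien-1-yl]benzene | COc1cccc(OC)c1/C=C/C(C)=C
F3 | step 5 | (1S,2S)-2-(2,6-dimethoxyphenyl)-1,4-dimethylcyclohex-3-ene-1-carbaldehyde (formyl cis to aryl) | O=C[C@@]1(C)CCC(C)=C[C@H]1c1c(OC)cccc1OC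
F4 | step 6 | 2-{[(1S,2R)-2-(2,6-dimethoxyphenyl)-1,4-dimethylcyclohex-3-en-1-yl]methyl}-4,4,5,5-tetramethyl-1,3,2-dioxaborolane | CC1(C)OB(OC1(C)C)C[C@@]2(C)CCC(C)=C[C@H]2c2c(OC)cccc2OC
F5 | step 6 | [(1S,2R)-2-(2,6-dimethoxyphenyl)-1,4-dimethylcyclohex-3-en-1-yl]methanol | OC[C@@]1(C)CCC(C)=C[C@H]1c1c(OC)cccc1OC
F6 | step 12 | 8-ethenyl-7-methoxy-2H-chromen-2-one | COc1ccc2ccc(=O)oc2c1C=C
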